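The numbers in the tables are calculated on assumed constants; noise was put on by code.

Which flask holds more target after 3.0 min: Wednesday's, with 0.590 equiv of partner, or Thursday's, with 1.80 equiv, both at 1 mol% of precatalyst?

| flask | substrate | partner | precatalyst | remark | time |
|---|---|---|---|---|---|
| amber | 2 mM | 1.8 equiv | 1.5 mol% | run made earlier |  |
| green | 2 mM | 1.8 equiv | 2 mol% | run made earlier |  |
| Wednesday's | 2.0 mM | 0.590 equiv | 1 mol% |  | 3.0 min |
| Thursday's | 2.0 mM | 1.80 equiv | 1 mol% |  | 3.0 min |

| run | time / s | target / % | substrate / % |
|---|---|---|---|
| amber | 10.0 | 0.4 | 99.3 |
| amber | 12.0 | 1.7 | 94.6 |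
| amber | 20.0 | 4.1 | 92.5 |
| amber | 25.0 | 9.0 | 87.3 |
| amber | 30.0 | 10.7 | 85.1 |
| amber | 40.0 | 13.9 | 77.3 |
| green | 10.0 | 3.6 | 97.5 |
| green | 12.0 | 3.1 | 95.9 |
| green | 20.0 | 7.7 | 92.0 |
| green | 25.0 | 10.1 | 86.0 |
| green | 30.0 | 14.1 | 81.6 |
| green | 40.0 | 17.5 | 71.5 |

(each reading ± 1 percentage point)

- which one finishes higher in amount of target, in percent of the substrate charged ("neither" within 2 percentage points) (Wednesday's / Thursday's / neither)
- amount of target at the end, in percent of the substrate charged, Wednesday's
- amount of target at the end, in percent of the substrate charged, Thursday's

- the numbers in the tables scatter by 1 percentage point (one standard deviation)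

Follow one molecule of substrate. Between their last two readings, the amber and green runs together lost 18 percentage points of substrate but gained 6.6 points of target, so target is being used as well as made. This reckoning assumes that each target molecule used takes one more substrate with it. Target used over target made is then the difference of those two figures over their sum, 0.461, a reading with much scatter in it.

If using grows with c_target, the two rates meet at the mean target of those readings divided by that ratio, 30.5 % at the runs' mean loading. Scaling in proportion to loading, and to partner by assumption since both runs share one partner charge, gives 17.4 % for Thursday's flask and 5.71 % for Wednesday's. This is the balance level, the amount of target at which a flask makes it as fast as it uses it.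

The runs stood at half of their level after 40.0 s, a shorter time than 3.0 min, so this reckoning assumes that each of the two flasks stands near its level by 3.0 min. Wednesday's flask should therefore end at about a third of Thursday's, lower by 12 points, beyond the margin.

The forecast, holding that the “partner order is unknown from these runs”, gave 17 % for Wednesday's, 17.5 % for Thursday's, and so neither. The simulation gives 5.96 % for Wednesday's and 18.0 % for Thursday's, so the higher one is Thursday's.

    substrate + partner + catalyst ⇌ target + catalyst, rate k1*[substrate]*[partner]*[catalyst] forward; the back reaction follows from the equilibrium constant (K = 390 M⁻¹, k = 1.20 × 10⁵ M⁻² s⁻¹)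
    partner + precatalyst → catalyst + spent reagent (k = 9.80 M⁻¹ s⁻¹)
    substrate + target → side product (k = 10.0 M⁻¹ s⁻¹)
    target → over-reaction product (k = 1.20 × 10⁻⁵ s⁻¹)

The difference in partner is the main reason: Wednesday's flask, given 1.80 equiv of partner, stands at 18.0 % instead of 5.96 %. The balance levels of 5.71 % and 17.4 % stand beside the flasks' 5.96 % and 18.0 %. For a further flask, Thursday's with 3.10 equiv of partner, the balance level scales to 30.0 %, whereas that flask holds 26.3 % of target.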